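## Retrosynthetic overview
1. The last C–C bond is C10'–C11'. It is made by Stille coupling of polyenynyl stannane 48 (ring A to C11') with β-diketone vinyl iodide 24 (C10' to ring B), followed by removal of three silyl groups.
2. Stannane 48 comes from enynal 37 by two E-selective Horner–Wadsworth–Emmons olefinations: C11=C12 with C5 phosphonate 38, and C15=C15' with stannyl C6 phosphonate 46.
3. Iodide 24 comes from cyclopentyl methyl ketone 17 and (E)-3-iodo-2-methylacrolein 21 by aldol addition and oxidation.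
4. Both 37 and 17 come from one intermediate, silylated (4R,6R)-actinol 4. It is made from achiral ketoisophorone 1 by an ene-reductase and then a ketoreductase.
5. Ring order: the six-membered carbocycle is already present in 1 and is kept as ring A. Ring B (the cyclopentane) is made second, by stereospecific contraction of a Sharpless-derived 5,6-epoxide (step 10).

Assumption: the enol drawn in the target is the hydrogen-bonded tautomer that the C6'/C8' 1,3-diketone adopts spontaneously. Positions are given in carotenoid numbering, and TBS = tert-butyldimethylsilyl.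

## Route

### Common intermediate (steps 1–3)

**Step 1**
Reactants: 1 ketoisophorone (2,6,6-trimethylcyclohex-2-ene-1,4-dione)
Product: 2 (6R)-2,2,6-trimethylcyclohexane-1,4-dione ((6R)-levodione)
Conditions: ene-reductase (flavin-dependent Old Yellow Enzyme family, OYE2 type), NAD+ (cat.), formate dehydrogenase, HCO2Na, KH2PO4/K2HPO4 buffer pH 7.0, 30 °C
Reagents that add atoms: none
Why: In this biocatalytic asymmetric conjugate reduction the ene-reductase holds the activated C=C over its reduced flavin and adds hydride and proton trans across it from fixed faces, which sets the first stereocentre (6R) from an achiral substrate.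

**Step 2**
Reactants: 2 (6R)-levodione
Product: 3 (4R,6R)-4-hydroxy-2,2,6-trimethylcyclohexan-1-one ((4R,6R)-actinol)
Conditions: ketoreductase (NADH-dependent short-chain alcohol dehydrogenase, levodione reductase type), NAD+ (cat.), formate dehydrogenase, HCO2Na, KH2PO4/K2HPO4 buffer pH 7.0, 30 °C; recrystallise
Reagents that add atoms: none
Why: In this enzymatic asymmetric ketone reduction the ketoreductase accepts only the unhindered C4 carbonyl and transfers the NADH hydride to one face, giving the 4R carbinol that becomes both C3 and C3' of the target.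

**Step 3**
Reactants: 3 (4R,6R)-actinol
Product: 4 (4R,6R)-4-(TBSO)-2,2,6-trimethylcyclohexan-1-one
Conditions: t-BuMe2SiCl, imidazole, DMF, rt
Reagents that add atoms: tert-butyldimethylsilyl chloride, CC(C)(C)[Si](C)(C)Cl
Why: Imidazole-promoted silyl ether formation masks the only hydroxyl against the bases, hydrides and oxidants used later and touches no stereocentre.

### Ring B and iodide 24 (steps 4–17)

**Step 4**
Reactants: 4 silylated actinol
Product: 6 (4R)-4-(TBSO)-2,6,6-trimethylcyclohex-1-en-1-yl trifluoromethanesulfonate, via potassium enolate 5 (not isolated)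
Conditions: KN(SiMe3)2, THF, −78 °C; then PhNTf2, −78 °C → rt
Reagents that add atoms: N-phenylbis(trifluoromethanesulfonimide), O=S(=O)(N(c1ccccc1)S(=O)(=O)C(F)(F)F)C(F)(F)F
Why: Only the methyl-bearing α-carbon has a hydrogen (the other is quaternary), so enolisation is regiospecific, and O-triflation (enol triflate formation) erases that centre while the carbinol centre is kept.

**Step 5**
Reactants: 6 enol triflate
Product: 7 methyl (4R)-4-(TBSO)-2,6,6-trimethylcyclohex-1-ene-1-carboxylate
Conditions: Pd(OAc)2 (5 mol %), PPh3 (10 mol %), CO (1 atm), MeOH, Et3N, DMF, 60 °C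
Reagents that add atoms: carbon monoxide, [C-]#[O+]; methanol, CO
Why: In this palladium-catalysed methoxycarbonylation zerovalent palladium inserts into the C–OTf bond, CO inserts, and methanol cleaves the acyl-palladium to give the enoate.

**Step 6**
Reactants: 7 enoate
Product: 8 [(4R)-4-(TBSO)-2,6,6-trimethylcyclohex-1-en-1-yl]methanol
Conditions: i-Bu2AlH (2.5 equiv), CH2Cl2, −78 → 0 °C
Reagents that add atoms: none
Why: Hydride 1,2-reduction of the conjugated ester with i-Bu2AlH gives the allylic alcohol without touching the tetrasubstituted alkene or the silyl ether.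

**Step 7**
Reactants: 8 allylic alcohol
Product: 9 [(1R,4S,6R)-4-(TBSO)-2,2,6-trimethyl-7-oxabicyclo[4.1.0]heptan-1-yl]methanol
Conditions: Ti(Oi-Pr)4 (20 mol %), D-(−)-diethyl tartrate (24 mol %), t-BuOOH, 4 Å molecular sieves, CH2Cl2, −20 °C
Reagents that add atoms: tert-butyl hydroperoxide, CC(C)(C)OO
Why: In this Sharpless asymmetric epoxidation the titanium–D-tartrate catalyst delivers oxygen to the alkene face anti to the C3 silyloxy group, setting C5 and C6 in the (3S,5R,6R) array (carotenoid numbering).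

**Step 8**
Reactants: 9 epoxy alcohol
Product: 10 (1S,4S,6R)-4-(TBSO)-2,2,6-trimethyl-7-oxabicyclo[4.1.0]heptane-1-carbaldehyde
Conditions: [n-Pr4N][RuO4] (5 mol %), N-methylmorpholine N-oxide, 4 Å molecular sieves, CH2Cl2, rt
Reagents that add atoms: none
Why: The Ley–Griffith oxidation is neutral, so the acid-labile tetrasubstituted epoxide survives, and the aldehyde has no α-hydrogen to epimerise.

**Step 9**
Reactants: 10 epoxy aldehyde
Product: 11 ethyl (2E)-3-[(1S,4S,6R)-4-(TBSO)-2,2,6-trimethyl-7-oxabicyclo[4.1.0]heptan-1-yl]prop-2-enoate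
Conditions: (EtO)2P(O)CH2CO2Et, NaH, THF, 0 °C → rt
Reagents that add atoms: triethyl phosphonoacetate, CCOC(=O)CP(=O)(OCC)OCC
Why: The Horner–Wadsworth–Emmons reaction of a stabilised phosphonate anion copes with the hindered aldehyde and gives the E-acrylate, which is the electron-withdrawing substituent that the next step needs at C6.

**Step 10**
Reactants: 11 epoxy enoate
Product: 12 ethyl (2E)-4-[(1R,4S)-4-(TBSO)-1,2,2-trimethylcyclopentyl]-4-oxobut-2-enoate
Conditions: SnCl4 (1.5 equiv), CH2Cl2, −78 → −20 °C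
Reagents that add atoms: none
Why: In this Lewis acid-promoted semipinacol (Meinwald-type) ring contraction the acrylate destabilises a cation at C6, so the C5–O bond ionises and the C1–C6 ring bond migrates to C5 anti to the leaving oxygen, which forms ring B, sets the quaternary C5' (R, methyl cis to the silyloxy group) by inversion and turns C6 into the ketone.

**Step 11**
Reactants: 12 cyclopentyl keto enoate
Product: 14 2-[(1R,4S)-4-(TBSO)-1,2,2-trimethylcyclopentyl]-2-oxoacetaldehyde, via secondary ozonide 13 (not isolated)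
Conditions: O3, CH2Cl2, −78 °C; then Me2S, −78 °C → rt
Reagents that add atoms: ozone, [O-][O+]=O
Why: Ozonolysis (Criegee mechanism) cleaves the only C=C, as it does for fumarate-type alkenes, and leaves the silyl ether and both stereocentres untouched.

**Step 12**
Reactants: 14 keto aldehyde
Product: 15 (1R,4S)-4-(TBSO)-1,2,2-trimethylcyclopentane-1-carboxylic acid
Conditions: 30% H2O2, NaOH, THF–H2O, 0 °C; then aq. HCl to pH 3
Reagents that add atoms: hydrogen peroxide, OO
Why: In this alkaline peroxide cleavage of a 1,2-dicarbonyl, hydroperoxide adds to the unhindered formyl group and a Baeyer–Villiger-type acyl shift gives a mixed anhydride that hydrolyses to the acid and formate.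

**Step 13**
Reactants: 15 cyclopentanecarboxylic acid
Product: 17 1-[(1R,4S)-4-(TBSO)-1,2,2-trimethylcyclopentyl]ethan-1-one, via dilithium gem-diolate 16 (not isolated)
Conditions: MeLi (3 equiv), Et2O, 0 °C → rt; then H2O
Reagents that add atoms: methyllithium, [Li]C
Why: Addition of an organolithium to a lithium carboxylate stops at the stable gem-diolate, which collapses to the methyl ketone only on quench, so the hindered acid gives no tertiary alcohol.

**Step 14**
Reactants: 18 propargyl alcohol
Product: 20 (E)-3-iodo-2-methylprop-2-en-1-ol, via vinylalane 19 (not isolated)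
Conditions: Me3Al (3 equiv), Cp2ZrCl2 (25 mol %), CH2Cl2, 0 °C → rt; then I2, THF, −30 °C
Reagents that add atoms: trimethylaluminium, C[Al](C)C; iodine, [I][I]
Why: Negishi zirconium-catalysed carboalumination adds methyl and aluminium syn with aluminium at the terminus, and iodinolysis proceeds with retention, which fixes the 9'E geometry.

**Step 15**
Reactants: 20 iodo allylic alcohol
Product: 21 (E)-3-iodo-2-methylprop-2-enal
Conditions: MnO2, CH2Cl2, rt, dark
Reagents that add atoms: none
Why: MnO2 oxidation of an allylic alcohol is neutral and keeps both the vinyl iodide and the alkene geometry.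

**Step 16**
Reactants: 17 cyclopentyl methyl ketone; 21 (E)-3-iodo-2-methylprop-2-enal
Product: 23 (4E)-3-hydroxy-5-iodo-4-methyl-1-[(1R,4S)-4-(TBSO)-1,2,2-trimethylcyclopentyl]pent-4-en-1-one (both C3 epimers), via lithium enolate 22 (not isolated)
Conditions: LiN(i-Pr)2, THF, −78 °C; then 21, −78 °C; then H2O
Reagents that add atoms: none
Why: In this directed aldol addition, 17 can enolise only at its methyl group, the lithium enolate adds 1,2 to the enal at low temperature, and the new carbinol centre needs no control because the next step destroys it.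

**Step 17**
Reactants: 23 β-hydroxy ketone
Product: 24 (2Z,4E)-3-hydroxy-5-iodo-4-methyl-1-[(1R,4S)-4-(TBSO)-1,2,2-trimethylcyclopentyl]penta-2,4-dien-1-one (enol form of the 1,3-diketone)
Conditions: 2-iodoxybenzoic acid (2 equiv), EtOAc, 75 °C
Reagents that add atoms: none
Why: Oxidation of a β-hydroxy ketone with 2-iodoxybenzoic acid gives the 1,3-diketone without retro-aldol cleavage or over-oxidation at the central carbon, and the product rests as the chelated enol.

### Ring A and aldehyde 42 (steps 18–30)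

**Step 18**
Reactants: 4 silylated actinol
Product: 26 (4R)-4-(TBSO)-2,6,6-trimethyl-1-(trimethylsilyloxy)cyclohex-1-ene, via lithium enolate 25 (not isolated)
Conditions: LiN(i-Pr)2, THF, −78 °C; then Me3SiCl, −78 °C → rt
Reagents that add atoms: trimethylsilyl chloride, C[Si](C)(C)Cl
Why: Silyl enol ether formation is regiospecific because only one α-carbon carries hydrogen.

**Step 19**
Reactants: 26 silyl enol ether
Product: 27 (4S)-4-(TBSO)-2,6,6-trimethylcyclohex-2-en-1-one
Conditions: Pd(OAc)2 (1.05 equiv), MeCN, rt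
Reagents that add atoms: none
Why: In the Saegusa–Ito oxidation the divalent palladium enolate undergoes β-hydride elimination toward the ring CH2 to give the endocyclic enone, and the carbinol centre is unchanged in space (its descriptor changes only by priority).

**Step 20**
Reactants: 28 (E)-3-methylpent-2-en-4-yn-1-ol
Product: 29 (E)-5-(TBSO)-3-methylpent-3-en-1-yne
Conditions: t-BuMe2SiCl, imidazole, CH2Cl2, rt
Reagents that add atoms: tert-butyldimethylsilyl chloride, CC(C)(C)[Si](C)(C)Cl
Why: Silyl protection of the primary alcohol allows clean monolithiation of the alkyne, and the stereodefined alkene of 28 becomes the 9E bond.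

**Step 21**
Reactants: 29 silylated enyne; 27 enone
Product: 31 (4S)-4-(TBSO)-1-[(3E)-5-(TBSO)-3-methylpent-3-en-1-yn-1-yl]-2,6,6-trimethylcyclohex-2-en-1-ol (both C1 epimers), via lithium acetylide 30 (not isolated)
Conditions: 29, n-BuLi, THF, −78 °C; then 27, −78 → −20 °C; then H2O
Reagents that add atoms: none
Why: In this acetylide 1,2-addition the slim, hard nucleophile reaches the hindered enone carbonyl, and the new tertiary carbinol centre needs no control because the next step erases it.

**Step 22**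
Reactants: 31 tertiary allylic alcohol
Product: 32 (6S)-6-(TBSO)-3-[(3E)-5-(TBSO)-3-methylpent-3-en-1-yn-1-yl]-2,4,4-trimethylcyclohex-2-en-1-one
Conditions: [C5H5NH][CrO3Cl] (3 equiv), 4 Å molecular sieves, CH2Cl2, rt
Reagents that add atoms: pyridinium chlorochromate (gives the new carbonyl oxygen), [O-][Cr](=O)(=O)Cl.c1cc[nH+]cc1
Why: In the Babler–Dauben oxidative transposition the chromate ester of the tertiary allylic alcohol shifts by a [3,3] process to C4 and is oxidised there, which places the C5=C6 alkene in conjugation with the alkyne and the ketone at C4 without touching C3.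

**Step 23**
Reactants: 32 bis-silylated enone
Product: 33 (6S)-6-hydroxy-3-[(3E)-5-hydroxy-3-methylpent-3-en-1-yn-1-yl]-2,4,4-trimethylcyclohex-2-en-1-one
Conditions: 48% aq. HF, MeCN, 0 °C → rt
Reagents that add atoms: none
Why: Acidic fluoride desilylation frees the C3 hydroxyl for the next step and avoids base, which could epimerise or autoxidise the α-ketol.

**Step 24**
Reactants: 33 α-hydroxy enone
Product: 34 (1S,2S)-4-[(3E)-5-hydroxy-3-methylpent-3-en-1-yn-1-yl]-3,5,5-trimethylcyclohex-3-ene-1,2-diol (trans diol)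
Conditions: Me4N[BH(OAc)3] (5 equiv), MeCN–AcOH (1:1), −30 °C; chromatography
Reagents that add atoms: none
Why: In this hydroxyl-directed (Evans–Saksena type) reduction the reagent is too weak to reduce the enone on its own, so hydride arrives only from the borate bound to the C3 oxygen, on the face of that C–O bond, which sets C4 (S) with its hydroxyl trans to the C3 hydroxyl.

**Step 25**
Reactants: 34 triol
Product: 35 tris-TBS ether of 34
Conditions: t-BuMe2SiOTf (4 equiv), 2,6-lutidine, CH2Cl2, −78 → 0 °C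
Reagents that add atoms: tert-butyldimethylsilyl triflate, CC(C)(C)[Si](C)(C)OS(=O)(=O)C(F)(F)F
Why: Exhaustive silylation with the reactive triflate covers even the hindered allylic C4 hydroxyl, which must be protected against the later MnO2 oxidations.

**Step 26**
Reactants: 35 tris-silyl ether
Product: 36 (2E)-5-[(3S,4S)-3,4-bis(TBSO)-2,6,6-trimethylcyclohex-1-en-1-yl]-3-methylpent-2-en-4-yn-1-ol
Conditions: pyridinium p-toluenesulfonate (20 mol %), MeOH–CH2Cl2, 0 °C
Reagents that add atoms: none
Why: Selective acid-catalysed methanolysis works here because the unhindered primary silyl ether is cleaved far faster than the two crowded secondary ones.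

**Step 27**
Reactants: 36 primary allylic alcohol
Product: 37 (2E)-5-[(3S,4S)-3,4-bis(TBSO)-2,6,6-trimethylcyclohex-1-en-1-yl]-3-methylpent-2-en-4-ynal
Conditions: MnO2, CH2Cl2, rt
Reagents that add atoms: none
Why: MnO2 allylic oxidation gives the enynal under neutral conditions with the 9E geometry retained.

**Step 28**
Reactants: 37 enynal; 38 ethyl (2E)-4-(diethoxyphosphoryl)-3-methylbut-2-enoate
Product: 40 ethyl (2E,4E,6E)-9-[(3S,4S)-3,4-bis(TBSO)-2,6,6-trimethylcyclohex-1-en-1-yl]-3,7-dimethylnona-2,4,6-trien-8-ynoate, via lithiated phosphonate 39 (not isolated)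
Conditions: 38, n-BuLi, THF–DMPU, −78 °C; then 37, −78 → 0 °C
Reagents that add atoms: none
Why: This vinylogous Horner–Wadsworth–Emmons olefination, the standard C5 extension of retinoid chemistry, forms C11=C12 as the E alkene and keeps 13E under lithium/DMPU conditions.

**Step 29**
Reactants: 40 trienynoate
Product: 41 (2E,4E,6E)-9-[(3S,4S)-3,4-bis(TBSO)-2,6,6-trimethylcyclohex-1-en-1-yl]-3,7-dimethylnona-2,4,6-trien-8-yn-1-ol
Conditions: i-Bu2AlH (2.5 equiv), CH2Cl2, −78 °C
Reagents that add atoms: none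
Why: 1,2-Reduction of the conjugated ester at low temperature leaves the enyne, the polyene and the silyl ethers alone.

**Step 30**
Reactants: 41 trienynol
Product: 42 (2E,4E,6E)-9-[(3S,4S)-3,4-bis(TBSO)-2,6,6-trimethylcyclohex-1-en-1-yl]-3,7-dimethylnona-2,4,6-trien-8-ynal
Conditions: MnO2, CH2Cl2, rt, dark
Reagents that add atoms: none
Why: MnO2 allylic oxidation is the mildest way to a polyenal and causes no E/Z scrambling in the dark.

### Stannyl phosphonate 46 (steps 31–33)

**Step 31**
Reactants: 28 (E)-3-methylpent-2-en-4-yn-1-ol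
Product: 43 (2E,4E)-3-methyl-5-(tributylstannyl)penta-2,4-dien-1-ol
Conditions: n-Bu3SnH, PdCl2(PPh3)2 (2 mol %), THF, 0 °C → rt; chromatography on Et3N-treated silica
Reagents that add atoms: tributyltin hydride, CCCC[SnH](CCCC)CCCC
Why: Palladium-catalysed hydrostannation adds Sn–H syn with tin mainly at the unhindered terminus, giving the E vinylstannane (the future 11'E bond), while the alkene of 28 supplies 13'E.

**Step 32**
Reactants: 43 stannyl dienol
Product: 45 tributyl[(1E,3E)-5-bromo-3-methylpenta-1,3-dien-1-yl]stannane, via allylic mesylate 44 (not isolated)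
Conditions: MeSO2Cl, Et3N, CH2Cl2, −40 °C; then LiBr, THF, −40 → 0 °C
Reagents that add atoms: lithium bromide, [Li+].[Br-]
Why: Mesylation followed by SN2 displacement with bromide avoids acidic or electrophilic halogen reagents that would cleave the C–Sn bond.

**Step 33**
Reactants: 45 allylic bromide
Product: 46 diethyl [(2E,4E)-3-methyl-5-(tributylstannyl)penta-2,4-dien-1-yl]phosphonate
Conditions: P(OEt)3, toluene, 90 °C
Reagents that add atoms: triethyl phosphite, CCOP(OCC)OCC
Why: The Michaelis–Arbuzov reaction of a primary allylic bromide is neutral and leaves the vinylstannane and both alkene geometries intact.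

### Union and deprotection (steps 34–36)

**Step 34**
Reactants: 42 trienynal; 46 stannyl dienylphosphonate
Product: 48 tributyl[(1E,3E,5E,7E,9E,11E)-14-[(3S,4S)-3,4-bis(TBSO)-2,6,6-trimethylcyclohex-1-en-1-yl]-3,8,12-trimethyltetradeca-1,3,5,7,9,11-hexaen-13-yn-1-yl]stannane, via sodiated phosphonate 47 (not isolated)
Conditions: 46, NaN(SiMe3)2, THF, −78 °C; then 42, −78 → 0 °C, dark; filtration through Et3N-treated silica
Reagents that add atoms: none
Why: Horner–Wadsworth–Emmons olefination with an allylic phosphonate forms the central C15=C15' bond as the E alkene, and the amide base does not exchange with tin.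

**Step 35**
Reactants: 48 polyenynyl stannane; 24 β-diketone vinyl iodide
Product: 49 3,4,3'-tris-O-TBS ether of the target
Conditions: Pd2(dba)3·CHCl3 (5 mol %), AsPh3 (40 mol %), DMF, rt → 40 °C, dark, Ar
Reagents that add atoms: none
Why: The Stille cross-coupling is base-free and stereoretentive at both sp2 carbons, so the activated β-iodoenone-type iodide couples at C10'–C11' while the free enol, the alkyne and the silyl ethers are tolerated.

**Step 36**
Reactants: 49 tris-silyl ether
Product: 50 (3S,4S,3'S,5'R)-3,4,3',8'-tetrahydroxy-7,8-didehydro-β,κ-caroten-6'-one (target)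
Conditions: n-Bu4NF (10 equiv), THF, rt, dark; then pH 7 buffer
Reagents that add atoms: none
Why: Fluoride-mediated desilylation avoids acid, which would ionise the allylic C4 hydroxyl, and the diketone merely rests as its inert enolate until the neutral work-up.

## Compound list
1 | ketoisophorone (2,6,6-trimethylcyclohex-2-ene-1,4-dione) | CC1=CC(=O)CC(C)(C)C1=O | starting material
2 | (6R)-levodione | C[C@@H]1CC(=O)CC(C)(C)C1=O | intermediate
3 | (4R,6R)-actinol | C[C@@H]1C[C@@H](O)CC(C)(C)C1=O | intermediate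
4 | (4R,6R)-4-(TBSO)-2,2,6-trimethylcyclohexan-1-one | C[C@@H]1C[C@@H](O[Si](C)(C)C(C)(C)C)CC(C)(C)C1=O | intermediate
5 | potassium enolate of 4 | CC1=C(O[K])C(C)(C)C[C@H](O[Si](C)(C)C(C)(C)C)C1 | intermediate (not isolated)
6 | (4R)-4-(TBSO)-2,6,6-trimethylcyclohex-1-en-1-yl triflate | CC1=C(OS(=O)(=O)C(F)(F)F)C(C)(C)C[C@H](O[Si](C)(C)C(C)(C)C)C1 | intermediate
7 | methyl (4R)-4-(TBSO)-2,6,6-trimethylcyclohex-1-ene-1-carboxylate | CC1=C(C(=O)OC)C(C)(C)C[C@H](O[Si](C)(C)C(C)(C)C)C1 | intermediate
8 | [(4R)-4-(TBSO)-2,6,6-trimethylcyclohex-1-en-1-yl]methanol | CC1=C(CO)C(C)(C)C[C@H](O[Si](C)(C)C(C)(C)C)C1 | intermediate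
9 | (1R,4S,6R)-epoxy alcohol, oxygen anti to OTBS | C[C@]12O[C@@]1(CO)C(C)(C)C[C@H](O[Si](C)(C)C(C)(C)C)C2 | intermediate
10 | (1S,4S,6R)-epoxy aldehyde | C[C@]12O[C@@]1(C=O)C(C)(C)C[C@H](O[Si](C)(C)C(C)(C)C)C2 | intermediate
11 | (E)-epoxy enoate | C[C@]12O[C@@]1(/C=C/C(=O)OCC)C(C)(C)C[C@H](O[Si](C)(C)C(C)(C)C)C2 | intermediate
12 | ethyl (2E)-4-[(1R,4S)-4-(TBSO)-1,2,2-trimethylcyclopentyl]-4-oxobut-2-enoate | CCOC(=O)/C=C/C(=O)[C@]1(C)C[C@@H](O[Si](C)(C)C(C)(C)C)CC1(C)C | intermediate
13 | secondary ozonide (1,2,4-trioxolane) of 12 | CCOC(=O)C1OOC(O1)C(=O)[C@]2(C)C[C@@H](O[Si](C)(C)C(C)(C)C)CC2(C)C | intermediate (not isolated)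
14 | 2-[(1R,4S)-4-(TBSO)-1,2,2-trimethylcyclopentyl]-2-oxoacetaldehyde | O=CC(=O)[C@]1(C)C[C@@H](O[Si](C)(C)C(C)(C)C)CC1(C)C | intermediate
15 | (1R,4S)-4-(TBSO)-1,2,2-trimethylcyclopentane-1-carboxylic acid | OC(=O)[C@]1(C)C[C@@H](O[Si](C)(C)C(C)(C)C)CC1(C)C | intermediate
16 | dilithium gem-diolate from 15 and MeLi | CC(O[Li])(O[Li])[C@]1(C)C[C@@H](O[Si](C)(C)C(C)(C)C)CC1(C)C | intermediate (not isolated)
17 | 1-[(1R,4S)-4-(TBSO)-1,2,2-trimethylcyclopentyl]ethan-1-one | CC(=O)[C@]1(C)C[C@@H](O[Si](C)(C)C(C)(C)C)CC1(C)C | intermediate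
18 | propargyl alcohol | C#CCO | starting material
19 | (E)-vinylalane, dimethylaluminium alkoxide | C[Al](C)/C=C(C)/CO[Al](C)C | intermediate (not isolated)
20 | (E)-3-iodo-2-methylprop-2-en-1-ol | OC/C(C)=C/I | intermediate
21 | (E)-3-iodo-2-methylprop-2-enal | O=C/C(C)=C/I | intermediate
22 | lithium enolate of 17 | C=C(O[Li])[C@]1(C)C[C@@H](O[Si](C)(C)C(C)(C)C)CC1(C)C | intermediate (not isolated)
23 | aldol adduct (carbinol epimers) | O=C(CC(O)/C(C)=C/I)[C@]1(C)C[C@@H](O[Si](C)(C)C(C)(C)C)CC1(C)C | intermediate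
24 | β-diketone vinyl iodide, chelated enol | I/C=C(C)/C(O)=C/C(=O)[C@]1(C)C[C@@H](O[Si](C)(C)C(C)(C)C)CC1(C)C | intermediate
25 | lithium enolate of 4 | CC1=C(O[Li])C(C)(C)C[C@H](O[Si](C)(C)C(C)(C)C)C1 | intermediate (not isolated)
26 | trimethylsilyl enol ether of 4 | CC1=C(O[Si](C)(C)C)C(C)(C)C[C@H](O[Si](C)(C)C(C)(C)C)C1 | intermediate
27 | (4S)-4-(TBSO)-2,6,6-trimethylcyclohex-2-en-1-one | CC1=C[C@@H](O[Si](C)(C)C(C)(C)C)CC(C)(C)C1=O | intermediate
28 | (E)-3-methylpent-2-en-4-yn-1-ol | C#C/C(C)=C/CO | starting material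
29 | TBS ether of 28 | C#C/C(C)=C/CO[Si](C)(C)C(C)(C)C | intermediate
30 | lithium acetylide of 29 | [Li]C#C/C(C)=C/CO[Si](C)(C)C(C)(C)C | intermediate (not isolated)
31 | tertiary allylic, propargylic alcohol (C6 epimers) | CC1=C[C@@H](O[Si](C)(C)C(C)(C)C)CC(C)(C)C1(O)C#C/C(C)=C/CO[Si](C)(C)C(C)(C)C | intermediate
32 | (3S)-3-OTBS-4-oxo enynyl enone | CC1=C(C#C/C(C)=C/CO[Si](C)(C)C(C)(C)C)C(C)(C)C[C@H](O[Si](C)(C)C(C)(C)C)C1=O | intermediate
33 | (3S)-3-hydroxy-4-oxo enynol | CC1=C(C#C/C(C)=C/CO)C(C)(C)C[C@H](O)C1=O | intermediate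
34 | (3S,4S)-trans-diol enynol (triol) | CC1=C(C#C/C(C)=C/CO)C(C)(C)C[C@H](O)[C@H]1O | intermediate
35 | tris-TBS ether of 34 | CC1=C(C#C/C(C)=C/CO[Si](C)(C)C(C)(C)C)C(C)(C)C[C@H](O[Si](C)(C)C(C)(C)C)[C@H]1O[Si](C)(C)C(C)(C)C | intermediate
36 | C15 enynol, 3,4-bis-TBS | CC1=C(C#C/C(C)=C/CO)C(C)(C)C[C@H](O[Si](C)(C)C(C)(C)C)[C@H]1O[Si](C)(C)C(C)(C)C | intermediate
37 | C15 enynal, 3,4-bis-TBS | CC1=C(C#C/C(C)=C/C=O)C(C)(C)C[C@H](O[Si](C)(C)C(C)(C)C)[C@H]1O[Si](C)(C)C(C)(C)C | intermediate
38 | ethyl (2E)-4-(diethoxyphosphoryl)-3-methylbut-2-enoate | CCOC(=O)/C=C(C)/CP(=O)(OCC)OCC | starting material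
39 | lithiated 38 | CCOC(=O)/C=C(C)/C([Li])P(=O)(OCC)OCC | intermediate (not isolated)
40 | C20 trienynoate | CC1=C(C#C/C(C)=C/C=C/C(C)=C/C(=O)OCC)C(C)(C)C[C@H](O[Si](C)(C)C(C)(C)C)[C@H]1O[Si](C)(C)C(C)(C)C | intermediate
41 | C20 trienynol | CC1=C(C#C/C(C)=C/C=C/C(C)=C/CO)C(C)(C)C[C@H](O[Si](C)(C)C(C)(C)C)[C@H]1O[Si](C)(C)C(C)(C)C | intermediate
42 | C20 trienynal | CC1=C(C#C/C(C)=C/C=C/C(C)=C/C=O)C(C)(C)C[C@H](O[Si](C)(C)C(C)(C)C)[C@H]1O[Si](C)(C)C(C)(C)C | intermediate
43 | (2E,4E)-3-methyl-5-(tributylstannyl)penta-2,4-dien-1-ol | OC/C=C(C)/C=C/[Sn](CCCC)(CCCC)CCCC | intermediate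
44 | methanesulfonate of 43 | CS(=O)(=O)OC/C=C(C)/C=C/[Sn](CCCC)(CCCC)CCCC | intermediate (not isolated)
45 | tributyl[(1E,3E)-5-bromo-3-methylpenta-1,3-dien-1-yl]stannane | BrC/C=C(C)/C=C/[Sn](CCCC)(CCCC)CCCC | intermediate
46 | diethyl [(2E,4E)-3-methyl-5-(tributylstannyl)penta-2,4-dien-1-yl]phosphonate | CCOP(=O)(OCC)C/C=C(C)/C=C/[Sn](CCCC)(CCCC)CCCC | intermediate
47 | sodiated 46 | CCOP(=O)(OCC)C([Na])/C=C(C)/C=C/[Sn](CCCC)(CCCC)CCCC | intermediate (not isolated)
48 | all-E C26 hexaenynyl stannane | CC1=C(C#C/C(C)=C/C=C/C(C)=C/C=C/C=C(C)/C=C/[Sn](CCCC)(CCCC)CCCC)C(C)(C)C[C@H](O[Si](C)(C)C(C)(C)C)[C@H]1O[Si](C)(C)C(C)(C)C | intermediate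
49 | 3,4,3'-tris-O-TBS target | CC1=C(C#C/C(C)=C/C=C/C(C)=C/C=C/C=C(C)/C=C/C=C(C)/C(O)=C/C(=O)[C@]2(C)C[C@@H](O[Si](C)(C)C(C)(C)C)CC2(C)C)C(C)(C)C[C@H](O[Si](C)(C)C(C)(C)C)[C@H]1O[Si](C)(C)C(C)(C)C | intermediate
50 | (3S,4S,3'S,5'R)-3,4,3',8'-tetrahydroxy-7,8-didehydro-β,κ-caroten-6'-one | CC1=C(C#C/C(C)=C/C=C/C(C)=C/C=C/C=C(C)/C=C/C=C(C)/C(O)=C/C(=O)[C@]2(C)C[C@@H](O)CC2(C)C)C(C)(C)C[C@H](O)[C@H]1O | target

## Step count and risks
Total steps: 36.

Longest linear sequence: 18 steps (1 → 2 → 3 → 4 → 26 → 27 → 31 → 32 → 33 → 34 → 35 → 36 → 37 → 40 → 41 → 42 → 48 → 49 → 50).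

**Step 10 (ring contraction).** The risks are opening at the wrong carbon, alkenyl migration, or elimination to an allylic alcohol.

**Step 24 (trans-selective reduction).** The risk is a poor trans:cis ratio.
The fallback sets out from enone 27 (with enyne 29) and comes back at tris-silyl ether 35. It sets the C4 oxygen by substrate-controlled epoxidation instead of ketone reduction.
- H2O2/NaOH in MeOH epoxidises 27 anti to the adjacent silyloxy group to give the trans-4,5-epoxy ketone F1.
- Reductive opening at the α-carbon with (PhSe)2/NaBH4 in EtOH–AcOH gives the β-hydroxy ketone with C4–OH trans to C3–OTBS F2.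
- t-BuMe2SiOTf/2,6-lutidine gives the 3,4-bis-TBS ketone F3.
- KN(SiMe3)2/PhNTf2 at −78 °C gives the 3,4-bis-TBS enol triflate F4.
- Sonogashira coupling of F4 with 29 (PdCl2(PPh3)2, CuI, i-Pr2NH, THF) gives 35.

**Step 35 (Stille coupling of the long stannane).** The risks are protodestannylation or decomposition of 48, or a sluggish coupling.
The fallback sets out from 24, 43 and 41 and comes back at 49. It closes the chain at the central double bond by Wittig olefination, with the diketone carried on the aldehyde partner as its inert enolate.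
- Stille coupling of 24 with the small, robust stannane 43 (same catalyst) gives the C20 trienol diketone F5.
- MnO2 gives the C20 trienal diketone F6.
- Separately, 41 is converted (MeSO2Cl, Et3N; LiBr) into the C20 allylic bromide F7.
- PPh3 in CH2Cl2 converts F7 into the C20 triphenylphosphonium bromide F8.
- F8 and F6 with excess NaOMe in CH2Cl2 give 49, and any 15Z isomer relaxes to all-E on gentle warming in the dark.

## Further compounds
F1 | step 24 | trans-4,5-epoxy ketone (oxygen anti to OTBS) | C[C@@]12O[C@@H]1[C@@H](O[Si](C)(C)C(C)(C)C)CC(C)(C)C2=O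
F2 | step 24 | β-hydroxy ketone with C4–OH trans to C3–OTBS (C5 epimers) | CC1C(=O)C(C)(C)C[C@H](O[Si](C)(C)C(C)(C)C)[C@H]1O
F3 | step 24 | 3,4-bis-TBS ketone (C5 epimers) | CC1C(=O)C(C)(C)C[C@H](O[Si](C)(C)C(C)(C)C)[C@H]1O[Si](C)(C)C(C)(C)C
F4 | step 24 | 3,4-bis-TBS enol triflate | CC1=C(OS(=O)(=O)C(F)(F)F)C(C)(C)C[C@H](O[Si](C)(C)C(C)(C)C)[C@H]1O[Si](C)(C)C(C)(C)C
F5 | step 35 | C20 trienol diketone | OC/C=C(C)/C=C/C=C(C)/C(O)=C/C(=O)[C@]1(C)C[C@@H](O[Si](C)(C)C(C)(C)C)CC1(C)C
F6 | step 35 | C20 trienal diketone | O=C/C=C(C)/C=C/C=C(C)/C(O)=C/C(=O)[C@]1(C)C[C@@H](O[Si](C)(C)C(C)(C)C)CC1(C)C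
F7 | step 35 | C20 allylic bromide | CC1=C(C#C/C(C)=C/C=C/C(C)=C/CBr)C(C)(C)C[C@H](O[Si](C)(C)C(C)(C)C)[C@H]1O[Si](C)(C)C(C)(C)C
F8 | step 35 | C20 triphenylphosphonium bromide | CC1=C(C#C/C(C)=C/C=C/C(C)=C/C[P+](c2ccccc2)(c2ccccc2)c2ccccc2)C(C)(C)C[C@H](O[Si](C)(C)C(C)(C)C)[C@H]1O[Si](C)(C)C(C)(C)C.[Br-]
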